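## Structural features

The target 30 is a flavone: a 4-pyranone (ring C) fused through C4a–C8a to ring A, with a 2,4-dihydroxyphenyl group (ring B) on C2 and a 3-methylbut-2-enyl (prenyl) chain on C3. Ring A is a phloroglucinol nucleus with oxygens on C5, C7 and C8a; only the C8a oxygen belongs to ring C (as O1). It is carbon-substituted at C4a and C8, and C6 is its only aromatic C–H. C8 carries a 2-hydroxy-3-methylbut-3-enyl chain whose carbinol carbon C2'' is the single stereocentre, (R), with no neighbouring stereocentre, so it must be set by a reagent and then only preserved. Three parts are fragile: the allylic carbinol beside the 7-hydroxyl (acid ionizes it or closes a ring onto O7), the prenyl group beside the 2'-hydroxyl (acid closes a pyran onto O2'), and the electron-rich tetraphenol itself. The real difficulty is regiochemical: the three ring A oxygens must be told apart so that one enters ring C while C8, not C6, bears the chiral chain, and all protecting groups must then come off without acid. The key step exploits the fact that ring A (C4a, C5, C6, C7, C8, C8a) can be assembled from a four-carbon vinylketene and a two-carbon ynol ether. The C8a oxygen is then born as the only free hydroxyl, C8 is the alkyne carbon already carrying the chain, and the C5 and C7 oxygens arrive as silyl ethers.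

## Logic of the disconnections

30 to 29. The five O–Si bonds (O5, O7, O2', O4', O2'') are cut last. Fluoride is the one deprotection that spares both the allylic carbinol and the prenyl group. The free polyphenol then appears only in the final flask. The demand is that every protecting group in 29 be a silyl ether.

29 to 27 (through 28). The O1–C2 bond of ring C is cut. This opens the pyranone to an acyclic 1,3-dicarbonyl compound. The forward condensation needs O8a to be the only free hydroxyl and an acid weak enough to leave six silyl ethers intact.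

27 to 21 and 25 (through 26). The C2–C3 bond is cut. C3 already carries its prenyl branch in 21, so ring B can arrive as an aroyl group that is first placed on O8a and then moved to C3. The gain is convergence: ring B is detached as a separate acid derivative. The forward step needs clean enolization toward C3 and silyl ethers that survive an amide base.

25 to 24 to 22 (through 23). The C–Cl bond and two O–Si bonds are cut. This leads to a commercial acid. The demand is a neutral activation of the acid.

21 to 20 to 17 and 18 (through 19). The C3–C4 bond is cut. A six-carbon nucleophile brings C3 and the whole prenyl chain in one piece. The gain is a simple aldehyde. The forward steps need addition to a hindered, chelated aldehyde and oxidation of a benzylic alcohol beside a free phenol.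

17 to 15 (through 16). The C4a–C4 bond is cut. The free hydroxyl of 15 directs a one-carbon electrophile to its only free ortho position, which is C4a. The demand is ortho, not para, selectivity.

15 to 10 and 8 (through 11, 12, 13, 14). The bonds C8–C8a, C6–C7 and C4a–C8a are cut. Ring A falls apart into a four-carbon piece and a two-carbon piece, and the three oxygens are differentiated by construction. The forward step needs one regiochemical outcome in the cycloaddition and partners that tolerate heat.

10 to 9. One O–Si bond is cut, which leads to a commercial dione. The demand is a silyl group bulky enough to make the vinylogous silyl ester handleable.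

8 to 5 (through 6, 7). The C7–C8 bond and the O7–Si bond are cut. The carbon that becomes C8 is inserted between the ester carbon and its α-methylene, so a simple ester becomes an ynol ether in one flask. The demand is that the β-silyloxy group is not eliminated by the strong bases.

5 to 4 to 1 and 2 (through 3). The O2''–Si bond and the C1''–C2'' bond are cut. An acetate aldol addition sets the only stereocentre catalytically from two small commercial compounds. The demand is high facial selectivity on a small conjugated aldehyde.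

## Other disconnections considered

Alternative 1: The cut is at the C2''–O bond, with the stereocentre introduced on a finished flavone.
- Forward key step: the E-allylic alcohol A1 would be epoxidized with Ti(OiPr)4, D-(−)-diethyl tartrate and tert-butyl hydroperoxide to the (2R,3R)-epoxy alcohol A2, forming C2''–O and C3''–O and closing the oxirane. Exchange of the primary hydroxyl for iodide and zinc reduction would then open the oxirane at C3'' and leave the (R)-carbinol A3, whose four acetals still have to be removed.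
- In favour: the stereocentre is set late by a catalytic, reagent-controlled reaction whose sense on E-2-methyl allylic alcohols is well established. The hydroxyl-directed epoxidation should leave the C3 prenyl alkene alone.
- Against: it does not address the ring A problem, namely telling O8a from O5 and O7 and placing a 4-hydroxyprenyl chain on C8 only. The chromone carbonyl and the ether oxygens can compete for titanium. Two more operations follow the key step. The acetals finally need acid in the presence of exactly the groups that acid destroys.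
- Comparison: Alternative 1 is the equal or the better of the chosen plan in stereocontrol, since no stereocentre has to be carried through strong base and heat. It is weaker in step economy after the key step and clearly weaker in the end-game, where the chosen plan needs only fluoride.

Alternative 2: The cut is at O1–C8a.
- Forward key step: the 2-bromoaryl 1,3-diketone A4 would be closed with CuI, 1,10-phenanthroline and Cs2CO3, the enol oxygen of the ring B carbonyl displacing bromide at C8a to give the protected flavone A5.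
- In favour: O1 comes from the diketone, so no ring A phenol has to be left free at the ring-closing stage. The conditions are basic and spare the allylic silyl ether. Only the ring B carbonyl oxygen can reach C8a through a six-membered transition state.
- Against: the bromide lies between the C8 chain and the C4a acyl group on a very electron-rich ring, a poor case for copper-mediated aryl–oxygen coupling. The 2-prenyl diketone enolizes poorly and may undergo retro-Claisen cleavage in hot carbonate. The regiochemical problem is only moved into the synthesis of the pentasubstituted arene A4. A5 still needs acid for its acetals.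
- Comparison: it is equal in ring C bonds formed at closure (one) and better in that the closure cannot choose a wrong oxygen. It is worse in access to the ring A piece and in the final deprotection.

Alternative 3: The cut takes C4 out as carbon monoxide.
- Forward key step: the ortho-iodophenol A6, CO and the aryl acetylene A7 would combine under PdCl2(PPh3)2 in diethylamine to give the 3-unsubstituted flavone A8, forming C4a–C4, C4–C3 and O1–C2 together.
- In favour: it is the most convergent assembly of ring C, three bonds from two simple halves and a gas, without strong base.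
- Against: A6 needs the same differentiated ring A phenol as 15 plus a selective iodination, so the hard problem is presupposed. The iodide is electron-rich and flanked by two oxygens, so oxidative addition is slow, and direct coupling without CO or five-membered closure may compete. C3 is left bare and must be prenylated afterwards. The acetals again need acid.
- Comparison: it is better in convergence and in bonds formed per step for ring C, and equal in its demand on ring A. It is poorer in overall step count once iodination and C3 prenylation are added, and poorer in the end-game.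

Key step: step 5

Assumption: the (R,R)-bisphosphoramide in step 1 is taken to deliver the ketene acetal to the Re face of methacrolein, which gives the (R)-ester; should the sense prove opposite, the (S,S)-catalyst is used and nothing else changes.

Atom labels follow flavone numbering (C2–C8a, C1'–C6', chain C1''–C4''). TBS = tert-butyldimethylsilyl, TIPS = triisopropylsilyl, TBSO and TIPSO are the corresponding silyloxy groups.

Step 1
Reactants: 1 methacrolein; 2 1-(tert-butyldimethylsilyloxy)-1-methoxyethene
Product: 4 methyl (R)-3-hydroxy-4-methylpent-4-enoate, via trichlorosilyl aldolate 3 (not isolated)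
Conditions: SiCl4 (1.1 equiv), (R,R)-N,N'-pentane-1,5-diylbis[N-methyl-3,5-dimethyl-3,5-dihydro-4H-dinaphtho[2,1-d:1',2'-f][1,3,2]diazaphosphepin-4-amine 4-oxide] (2 mol%), CH2Cl2, −78 °C; aq. NaHCO3
Reagents that add atoms: none
Why: Lewis-base-activated SiCl4 (a phosphoramide-bound trichlorosilyl cation) activates the conjugated aldehyde and the acetate ketene acetal adds in an open Mukaiyama-type aldol transition state. The C2-symmetric catalyst shields one face, so C1''–C2'' bond formation on the Re face of 1 sets the (R)-carbinol; the aldolate is held as 3 until hydrolysis.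

Step 2
Reactants: 4 methyl (R)-3-hydroxy-4-methylpent-4-enoate
Product: 5 methyl (R)-3-(TBSO)-4-methylpent-4-enoate
Conditions: TBSCl, imidazole, DMF, 25 °C
Reagents that add atoms: tert-butyl(chloro)dimethylsilane, C[Si](C)(Cl)C(C)(C)C
Why: Standard silylation of a secondary alcohol. The TBS ether tolerates amide and alkyllithium bases, heat and weak acid, and falls to fluoride at the end; the stereocentre is not involved.

Step 3
Reactants: 5 methyl (R)-3-(TBSO)-4-methylpent-4-enoate
Product: 8 (R)-4-(TBSO)-5-methyl-1-(TIPSO)hex-5-en-1-yne, via dibromoketone enolate 6 (not isolated), via lithium ynolate 7 (not isolated)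
Conditions: CH2Br2 (2.2 equiv), LiTMP (2.1 equiv), THF, −78 °C; LiHMDS (2 equiv), −78 → −20 °C; n-BuLi (4 equiv), −78 → 25 °C; TIPSCl (6 equiv), −78 → 0 °C
Reagents that add atoms: dibromomethane, BrCBr; chlorotriisopropylsilane, CC(C)[Si](Cl)(C(C)C)C(C)C
Why: Kowalski ester homologation: dibromomethyllithium adds to the ester, the dibromoketone is held as enolate 6, and bromine–lithium exchange triggers 1,2-migration of the alkyl group to the carbenoid carbon to give ynolate 7, which the bulky chlorosilane silylates on oxygen. The former ester carbon becomes the oxygen-bearing alkyne carbon (future C7) and the dibromomethane carbon becomes future C8; enolization toward CBr2 keeps the β-silyloxy group from eliminating and the stereocentre is untouched.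

Step 4
Reactants: 9 cyclobutane-1,3-dione
Product: 10 3-(TIPSO)cyclobut-2-en-1-one
Conditions: TIPSCl, Et3N, CH2Cl2, 0 °C
Reagents that add atoms: chlorotriisopropylsilane, CC(C)[Si](Cl)(C(C)C)C(C)C
Why: The dione is an enolized vinylogous acid and is silylated on oxygen like a carboxylic acid. The bulky TIPS group makes the vinylogous silyl ester handleable and a slow silyl donor.

Step 5
Reactants: 10 3-(TIPSO)cyclobut-2-en-1-one; 8 (R)-4-(TBSO)-5-methyl-1-(TIPSO)hex-5-en-1-yne
Product: 15 2-[(R)-2-(TBSO)-3-methylbut-3-enyl]-3,5-bis(TIPSO)phenol, via vinylketene 11 (not isolated), via vinylcyclobutenone 12 (not isolated), via dienylketene 13 (not isolated), via cyclohexadienone 14 (not isolated)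
Conditions: toluene, 110 °C, 10 (1.2 equiv) added over 4 h to 8
Reagents that add atoms: none
Why: Heat opens 10 by four-electron electrocyclic ring opening to vinylketene 11. 11 adds to 8 in a [2+2] cycloaddition in which the nucleophilic alkyne carbon bearing the chain attacks the ketene carbonyl carbon (C8–C8a) and the silyloxy carbon bonds to the ketene α-carbon (C6–C7), giving 12. 12 opens in a second four-electron electrocyclic step to dienylketene 13, which closes ring A by a thermal six-electron disrotatory electrocyclization forming C4a–C8a, and dienone 14 tautomerizes to the phenol. The closest known reaction is the Danheiser benzannulation of cyclobutenones with siloxyalkynes to resorcinol monosilyl ethers; 3-silyloxycyclobutenones are known compounds and oxygen-substituted cyclobutenones are established vinylketene precursors. No stereocentre is created, and C2'' lies two bonds from the alkyne, has no acidic hydrogen under neutral thermal conditions and is carried through unchanged. The selectivity needed is regiochemical in the [2+2] step and is secured by the polarization of the ynol ether, so the ketene oxygen ends as the only free hydroxyl (future O1) between C8 and the open C4a–H. The isopropenyl group does not compete because the electron-rich alkyne is the far better ketenophile and an intramolecular ketene–alkene addition would need a strained bicycle; slow addition of 10 keeps the ketene concentration low.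

Step 6
Reactants: 15 2-[(R)-2-(TBSO)-3-methylbut-3-enyl]-3,5-bis(TIPSO)phenol
Product: 17 3-[(R)-2-(TBSO)-3-methylbut-3-enyl]-2-hydroxy-4,6-bis(TIPSO)benzaldehyde, via hydroxymethylphenol 16 (not isolated)
Conditions: MgCl2 (2 equiv), Et3N (4 equiv), (CH2O)n (6 equiv), THF, 65 °C
Reagents that add atoms: paraformaldehyde (as formaldehyde), C=O
Why: Magnesium-mediated ortho-formylation (Casnati–Skattebøl): the magnesium phenoxide delivers formaldehyde through a six-membered chelate to the only free ortho carbon, C4a, and a second formaldehyde oxidizes 16 by Oppenauer-type hydride transfer. The para carbon C6 is not reached by this chelated pathway.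

Step 7
Reactants: 17 3-[(R)-2-(TBSO)-3-methylbut-3-enyl]-2-hydroxy-4,6-bis(TIPSO)benzaldehyde; 18 5-bromo-2-methylpent-2-ene
Product: 20 2-[(R)-2-(TBSO)-3-methylbut-3-enyl]-6-(1-hydroxy-5-methylhex-4-enyl)-3,5-bis(TIPSO)phenol (both epimers at the new carbinol), via homoprenylmagnesium bromide 19 (not isolated)
Conditions: 18, Mg, THF; then 17, −78 → 0 °C (2.5 equiv of 19); pH 7 buffer
Reagents that add atoms: none
Why: Grignard addition: the first equivalent of 19 deprotonates the phenol and the second adds to the chelated aldehyde, forming C3–C4. The new carbinol centre forms unselectively and is destroyed in step 8; magnesium counter-ions and low temperature disfavour migration of the neighbouring aryl TIPS group.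

Step 8
Reactants: 20 2-[(R)-2-(TBSO)-3-methylbut-3-enyl]-6-(1-hydroxy-5-methylhex-4-enyl)-3,5-bis(TIPSO)phenol
Product: 21 1-{3-[(R)-2-(TBSO)-3-methylbut-3-enyl]-2-hydroxy-4,6-bis(TIPSO)phenyl}-5-methylhex-4-en-1-one
Conditions: MnO2 (20 equiv), CH2Cl2, 25 °C
Reagents that add atoms: none
Why: Manganese dioxide oxidation of an activated benzylic alcohol under neutral conditions. The alkenes and silyl ethers are inert, and the product phenol is stabilized by its hydrogen bond to the new ketone.

Step 9
Reactants: 22 2,4-dihydroxybenzoic acid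
Product: 24 2,4-bis(TIPSO)benzoic acid, via silyl ester 23 (not isolated)
Conditions: TIPSOTf (3.3 equiv), Et3N, CH2Cl2, 0 → 25 °C; then K2CO3, THF/H2O, 0 °C; citric acid to pH 4
Reagents that add atoms: triisopropylsilyl trifluoromethanesulfonate, CC(C)[Si](OS(=O)(=O)C(F)(F)F)(C(C)C)C(C)C
Why: Exhaustive silylation followed by selective hydrolysis of the silyl ester, which is far more labile than the two aryl silyl ethers. TIPS is chosen on ring B because it is slow to migrate and survives amide bases.

Step 10
Reactants: 24 2,4-bis(TIPSO)benzoic acid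
Product: 25 2,4-bis(TIPSO)benzoyl chloride
Conditions: 1-chloro-N,N,2-trimethylprop-1-en-1-amine (1.2 equiv), CH2Cl2, 0 → 25 °C; used crude
Reagents that add atoms: 1-chloro-N,N,2-trimethylprop-1-en-1-amine, CC(C)=C(Cl)N(C)C
Why: The Ghosez reagent turns carboxylic acids into acid chlorides under neutral conditions with only an amide as by-product, so no hydrogen chloride threatens the aryl silyl ethers.

Step 11
Reactants: 21 1-{3-[(R)-2-(TBSO)-3-methylbut-3-enyl]-2-hydroxy-4,6-bis(TIPSO)phenyl}-5-methylhex-4-en-1-one; 25 2,4-bis(TIPSO)benzoyl chloride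
Product: 27 1-[2,4-bis(TIPSO)phenyl]-3-{3-[(R)-2-(TBSO)-3-methylbut-3-enyl]-2-hydroxy-4,6-bis(TIPSO)phenyl}-2-(3-methylbut-2-enyl)propane-1,3-dione (epimers at C3), via aryl ester 26 (not isolated)
Conditions: LiHMDS (1.05 equiv), THF, −78 °C; 25 (1.2 equiv), −78 → 0 °C; LiHMDS (2.5 equiv), −78 → −20 °C; aq. NH4Cl
Reagents that add atoms: none
Why: O-Acylation of the lithium phenoxide followed by Baker–Venkataraman rearrangement: the ketone enolate of 26 attacks the neighbouring aryl ester through a six-membered transition state and the aroyl group moves from O8a to C3, forming C2–C3. The non-nucleophilic base and low temperature protect the aryl silyl ethers, and the new C3 centre is lost in step 12.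

Step 12
Reactants: 27 1-[2,4-bis(TIPSO)phenyl]-3-{3-[(R)-2-(TBSO)-3-methylbut-3-enyl]-2-hydroxy-4,6-bis(TIPSO)phenyl}-2-(3-methylbut-2-enyl)propane-1,3-dione
Product: 29 8-[(R)-2-(TBSO)-3-methylbut-3-enyl]-3-(3-methylbut-2-enyl)-5,7-bis(TIPSO)-2-[2,4-bis(TIPSO)phenyl]chromen-4-one, via hemiketal 28 (not isolated)
Conditions: PPTS (0.2 equiv), 4 Å MS, toluene, 70 °C
Reagents that add atoms: none
Why: Acid-catalysed cyclodehydration of an o-hydroxyaryl 1,3-diketone: O8a, the only free hydroxyl, adds to the ring B carbonyl to give 28, and loss of water is driven by formation of the conjugated 4-pyranone. Pyridinium tosylate in an aprotic solvent is weak enough for the allylic TBS ether and the aryl TIPS ethers.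

Step 13
Reactants: 29 8-[(R)-2-(TBSO)-3-methylbut-3-enyl]-3-(3-methylbut-2-enyl)-5,7-bis(TIPSO)-2-[2,4-bis(TIPSO)phenyl]chromen-4-one
Product: 30 2-(2,4-dihydroxyphenyl)-5,7-dihydroxy-8-[(R)-2-hydroxy-3-methylbut-3-enyl]-3-(3-methylbut-2-enyl)chromen-4-one
Conditions: Bu4NF (6 equiv), AcOH (6 equiv), THF, 0 → 25 °C; pH 6 phosphate buffer
Reagents that add atoms: none
Why: Fluoride cleaves the four aryl TIPS ethers and the secondary TBS ether in one operation; acetic acid keeps the liberated phenols protonated. No acid strong enough to ionize the allylic carbinol or to cyclize the prenyl group onto O2' is present, so the (R)-centre is retained.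

## Compound list

1 | methacrolein | C=C(C)C=O | starting material
2 | 1-(tert-butyldimethylsilyloxy)-1-methoxyethene | C=C(OC)O[Si](C)(C)C(C)(C)C | starting material
3 | methyl (R)-4-methyl-3-(trichlorosilyloxy)pent-4-enoate | C=C(C)[C@H](O[Si](Cl)(Cl)Cl)CC(=O)OC | intermediate (not isolated)
4 | methyl (R)-3-hydroxy-4-methylpent-4-enoate | C=C(C)[C@H](O)CC(=O)OC | intermediate
5 | methyl (R)-3-(TBSO)-4-methylpent-4-enoate | C=C(C)[C@H](O[Si](C)(C)C(C)(C)C)CC(=O)OC | intermediate
6 | lithium enolate of (R)-1,1-dibromo-4-(TBSO)-5-methylhex-5-en-2-one | C=C(C)[C@H](O[Si](C)(C)C(C)(C)C)CC([O-])=C(Br)Br.[Li+] | intermediate (not isolated)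
7 | lithium (R)-4-(TBSO)-5-methylhex-5-en-1-yn-1-olate | C=C(C)[C@H](O[Si](C)(C)C(C)(C)C)CC#C[O-].[Li+] | intermediate (not isolated)
8 | (R)-4-(TBSO)-5-methyl-1-(TIPSO)hex-5-en-1-yne | C=C(C)[C@H](O[Si](C)(C)C(C)(C)C)CC#CO[Si](C(C)C)(C(C)C)C(C)C | intermediate
9 | cyclobutane-1,3-dione | O=C1CC(=O)C1 | starting material
10 | 3-(TIPSO)cyclobut-2-en-1-one | O=C1C=C(O[Si](C(C)C)(C(C)C)C(C)C)C1 | intermediate
11 | 3-(TIPSO)buta-1,3-dien-1-one | O=C=CC(=C)O[Si](C(C)C)(C(C)C)C(C)C | intermediate (not isolated)
12 | 2-[(R)-2-(TBSO)-3-methylbut-3-enyl]-3-(TIPSO)-4-[1-(TIPSO)vinyl]cyclobut-2-en-1-one (C4 unassigned) | C=C(C)[C@H](O[Si](C)(C)C(C)(C)C)CC1=C(O[Si](C(C)C)(C(C)C)C(C)C)C(C(=C)O[Si](C(C)C)(C(C)C)C(C)C)C1=O | intermediate (not isolated)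
13 | dienylketene, (R)-2-[2-(TBSO)-3-methylbut-3-enyl]-3,5-bis(TIPSO)hexa-1,3,5-trien-1-one | C=C(C)[C@H](O[Si](C)(C)C(C)(C)C)CC(=C=O)/C(O[Si](C(C)C)(C(C)C)C(C)C)=C\C(=C)O[Si](C(C)C)(C(C)C)C(C)C | intermediate (not isolated)
14 | 2-[(R)-2-(TBSO)-3-methylbut-3-enyl]-3,5-bis(TIPSO)cyclohexa-2,4-dien-1-one | C=C(C)[C@H](O[Si](C)(C)C(C)(C)C)CC1=C(O[Si](C(C)C)(C(C)C)C(C)C)C=C(O[Si](C(C)C)(C(C)C)C(C)C)CC1=O | intermediate (not isolated)
15 | 2-[(R)-2-(TBSO)-3-methylbut-3-enyl]-3,5-bis(TIPSO)phenol | C=C(C)[C@H](O[Si](C)(C)C(C)(C)C)Cc1c(O)cc(O[Si](C(C)C)(C(C)C)C(C)C)cc1O[Si](C(C)C)(C(C)C)C(C)C | intermediate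
16 | 2-(hydroxymethyl)-6-[(R)-2-(TBSO)-3-methylbut-3-enyl]-3,5-bis(TIPSO)phenol (as magnesium chelate) | C=C(C)[C@H](O[Si](C)(C)C(C)(C)C)Cc1c(O)c(CO)c(O[Si](C(C)C)(C(C)C)C(C)C)cc1O[Si](C(C)C)(C(C)C)C(C)C | intermediate (not isolated)
17 | 3-[(R)-2-(TBSO)-3-methylbut-3-enyl]-2-hydroxy-4,6-bis(TIPSO)benzaldehyde | C=C(C)[C@H](O[Si](C)(C)C(C)(C)C)Cc1c(O)c(C=O)c(O[Si](C(C)C)(C(C)C)C(C)C)cc1O[Si](C(C)C)(C(C)C)C(C)C | intermediate
18 | 5-bromo-2-methylpent-2-ene | CC(C)=CCCBr | starting material
19 | (4-methylpent-3-enyl)magnesium bromide | CC(C)=CCC[Mg]Br | intermediate (not isolated)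
20 | 2-[(R)-2-(TBSO)-3-methylbut-3-enyl]-6-(1-hydroxy-5-methylhex-4-enyl)-3,5-bis(TIPSO)phenol (epimers at the benzylic carbinol) | C=C(C)[C@H](O[Si](C)(C)C(C)(C)C)Cc1c(O)c(C(O)CCC=C(C)C)c(O[Si](C(C)C)(C(C)C)C(C)C)cc1O[Si](C(C)C)(C(C)C)C(C)C | intermediate
21 | 1-{3-[(R)-2-(TBSO)-3-methylbut-3-enyl]-2-hydroxy-4,6-bis(TIPSO)phenyl}-5-methylhex-4-en-1-one | C=C(C)[C@H](O[Si](C)(C)C(C)(C)C)Cc1c(O)c(C(=O)CCC=C(C)C)c(O[Si](C(C)C)(C(C)C)C(C)C)cc1O[Si](C(C)C)(C(C)C)C(C)C | intermediate
22 | 2,4-dihydroxybenzoic acid | O=C(O)c1ccc(O)cc1O | starting material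
23 | triisopropylsilyl 2,4-bis(TIPSO)benzoate | O=C(O[Si](C(C)C)(C(C)C)C(C)C)c1ccc(O[Si](C(C)C)(C(C)C)C(C)C)cc1O[Si](C(C)C)(C(C)C)C(C)C | intermediate (not isolated)
24 | 2,4-bis(TIPSO)benzoic acid | O=C(O)c1ccc(O[Si](C(C)C)(C(C)C)C(C)C)cc1O[Si](C(C)C)(C(C)C)C(C)C | intermediate
25 | 2,4-bis(TIPSO)benzoyl chloride | O=C(Cl)c1ccc(O[Si](C(C)C)(C(C)C)C(C)C)cc1O[Si](C(C)C)(C(C)C)C(C)C | intermediate
26 | 2-[(R)-2-(TBSO)-3-methylbut-3-enyl]-6-(5-methylhex-4-enoyl)-3,5-bis(TIPSO)phenyl 2,4-bis(TIPSO)benzoate | C=C(C)[C@H](O[Si](C)(C)C(C)(C)C)Cc1c(OC(=O)c2ccc(O[Si](C(C)C)(C(C)C)C(C)C)cc2O[Si](C(C)C)(C(C)C)C(C)C)c(C(=O)CCC=C(C)C)c(O[Si](C(C)C)(C(C)C)C(C)C)cc1O[Si](C(C)C)(C(C)C)C(C)C | intermediate (not isolated)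
27 | 1-[2,4-bis(TIPSO)phenyl]-3-{3-[(R)-2-(TBSO)-3-methylbut-3-enyl]-2-hydroxy-4,6-bis(TIPSO)phenyl}-2-(3-methylbut-2-enyl)propane-1,3-dione (epimers at C2 of the dione) | C=C(C)[C@H](O[Si](C)(C)C(C)(C)C)Cc1c(O)c(C(=O)C(CC=C(C)C)C(=O)c2ccc(O[Si](C(C)C)(C(C)C)C(C)C)cc2O[Si](C(C)C)(C(C)C)C(C)C)c(O[Si](C(C)C)(C(C)C)C(C)C)cc1O[Si](C(C)C)(C(C)C)C(C)C | intermediate
28 | 2-hydroxy-2,3-dihydro form of 29 (hemiketal, C2 and C3 unassigned) | C=C(C)[C@H](O[Si](C)(C)C(C)(C)C)Cc1c(O[Si](C(C)C)(C(C)C)C(C)C)cc(O[Si](C(C)C)(C(C)C)C(C)C)c2c1OC(O)(c1ccc(O[Si](C(C)C)(C(C)C)C(C)C)cc1O[Si](C(C)C)(C(C)C)C(C)C)C(CC=C(C)C)C2=O | intermediate (not isolated)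
29 | 8-[(R)-2-(TBSO)-3-methylbut-3-enyl]-3-(3-methylbut-2-enyl)-5,7-bis(TIPSO)-2-[2,4-bis(TIPSO)phenyl]chromen-4-one | C=C(C)[C@H](O[Si](C)(C)C(C)(C)C)Cc1c(O[Si](C(C)C)(C(C)C)C(C)C)cc(O[Si](C(C)C)(C(C)C)C(C)C)c2c(=O)c(CC=C(C)C)c(-c3ccc(O[Si](C(C)C)(C(C)C)C(C)C)cc3O[Si](C(C)C)(C(C)C)C(C)C)oc12 | intermediate
30 | 2-(2,4-dihydroxyphenyl)-5,7-dihydroxy-8-[(R)-2-hydroxy-3-methylbut-3-enyl]-3-(3-methylbut-2-enyl)chromen-4-one | C=C(C)[C@H](O)Cc1c(O)cc(O)c2c(=O)c(CC=C(C)C)c(-c3ccc(O)cc3O)oc12 | target

## Step count and least certain steps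

Total step count: 13. Longest linear sequence: 10 steps (steps 1, 2, 3, 5, 6, 7, 8, 11, 12, 13).

Step 5 (key step). Three processes are the most likely to go wrong.
- Ring opening of the push–pull cyclobutenone 10 may be slow, so that ketene dimerization and decomposition outrun the cycloaddition.
- The vinylketene may acylate the product phenol.
- 10 may transfer its TIPS group to the phenol, which would erase the distinction between O8a and the other two oxygens.

Fallback, setting out from 8 and coming back at 15: the same vinylketene 11 is generated at ambient temperature by photochemical Wolff rearrangement of a diazoketone (the diazoketone variant of the benzannulation). Commercial butane-2,3-dione is mono-silylated (TIPSOTf, Et3N) to 3-(triisopropylsilyloxy)but-3-en-2-one F1. Its lithium enolate is trifluoroacetylated with 2,2,2-trifluoroethyl trifluoroacetate to 1,1,1-trifluoro-5-(triisopropylsilyloxy)hex-5-ene-2,4-dione F2. Diazo transfer with methanesulfonyl azide and Et3N gives 1-diazo-3-(triisopropylsilyloxy)but-3-en-2-one F3. Irradiation of F3 with 8 in CH2Cl2, followed by brief warming to complete the electrocyclic steps, should give 15 without ever heating 10.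

Step 3. The strongly basic sequence may cause loss of the β-silyloxy group by elimination (if enolization occurs toward C1''), incomplete rearrangement of the carbenoid, or C-silylation of the ynolate to a silylketene. Fallback, setting out from 5 and coming back at 8 through 7: 5 is reduced with DIBAL-H at −78 °C to (R)-3-(tert-butyldimethylsilyloxy)-4-methylpent-4-enal F4. F4 is homologated with dimethyl (1-diazo-2-oxopropyl)phosphonate and K2CO3 in methanol to (R)-4-(tert-butyldimethylsilyloxy)-5-methylhex-5-en-1-yne F5. The lithium acetylide of F5 is oxidized with lithium tert-butyl peroxide to ynolate 7, which is silylated with TIPSOTf to 8.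

Step 11. O-Acylation of the hindered, hydrogen-bonded phenoxide may be incomplete, the 2'-O silyl group may migrate to the diketone enolate oxygen, or the product may undergo retro-Claisen cleavage. Fallback, setting out from 21 and coming back at 27: the C2–C3 bond is made by aldol addition instead of acyl transfer. Commercial 2,4-dihydroxybenzaldehyde is silylated (TIPSCl, imidazole) to 2,4-bis(triisopropylsilyloxy)benzaldehyde F6. The dianion of 21 (LiHMDS, 2.1 equiv, −78 °C) adds to F6 to give the β-hydroxy ketone 3-[2,4-bis(TIPSO)phenyl]-3-hydroxy-1-{3-[(R)-2-(TBSO)-3-methylbut-3-enyl]-2-hydroxy-4,6-bis(TIPSO)phenyl}-2-(3-methylbut-2-enyl)propan-1-one F7. Oxidation of F7 with Dess–Martin periodinane buffered with NaHCO3 gives 27.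

Step 12. Even weak acid may start loss of the allylic TBS ether or of an aryl silyl ether; if the 2'-O silyl group is lost, closure by the ring B oxygen onto the ring A carbonyl becomes possible. Fallback, setting out from 17 and coming back at 29: ring C is closed by conjugate addition to an ynone, without acid.
- 2,4-Bis(triisopropylsilyloxy)benzaldehyde F6 is converted with CBr4 and PPh3 to 1-(2,2-dibromovinyl)-2,4-bis(triisopropylsilyloxy)benzene F8, and with n-BuLi to 1-ethynyl-2,4-bis(triisopropylsilyloxy)benzene F9.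
- The lithium acetylide of F9 (2.2 equiv) adds to 17 to give the propargylic alcohol 2-{1-hydroxy-3-[2,4-bis(TIPSO)phenyl]prop-2-ynyl}-6-[(R)-2-(TBSO)-3-methylbut-3-enyl]-3,5-bis(TIPSO)phenol F10.
- MnO2 oxidizes F10 to the ynone 1-{3-[(R)-2-(TBSO)-3-methylbut-3-enyl]-2-hydroxy-4,6-bis(TIPSO)phenyl}-3-[2,4-bis(TIPSO)phenyl]prop-2-yn-1-one F11.
- Amine-mediated six-membered conjugate closure by O8a (diethylamine or catalytic 4-dimethylaminopyridine) gives the 3-unsubstituted flavone 8-[(R)-2-(TBSO)-3-methylbut-3-enyl]-5,7-bis(TIPSO)-2-[2,4-bis(TIPSO)phenyl]chromen-4-one F12.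
- Lithiation of F12 at C3 with LDA at −78 °C and alkylation with 1-bromo-3-methylbut-2-ene gives 29.

## Further compounds

F1 | step 5 | 3-(triisopropylsilyloxy)but-3-en-2-one | CC(=O)C(=C)O[Si](C(C)C)(C(C)C)C(C)C
F2 | step 5 | 1,1,1-trifluoro-5-(triisopropylsilyloxy)hex-5-ene-2,4-dione | O=C(CC(=O)C(=C)O[Si](C(C)C)(C(C)C)C(C)C)C(F)(F)F
F3 | step 5 | 1-diazo-3-(triisopropylsilyloxy)but-3-en-2-one | [N-]=[N+]=CC(=O)C(=C)O[Si](C(C)C)(C(C)C)C(C)C
F4 | step 3 | (R)-3-(tert-butyldimethylsilyloxy)-4-methylpent-4-enal | C=C(C)[C@H](O[Si](C)(C)C(C)(C)C)CC=O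
F5 | step 3 | (R)-4-(tert-butyldimethylsilyloxy)-5-methylhex-5-en-1-yne | C=C(C)[C@H](O[Si](C)(C)C(C)(C)C)CC#C
F6 | step 11 | 2,4-bis(triisopropylsilyloxy)benzaldehyde | O=Cc1ccc(O[Si](C(C)C)(C(C)C)C(C)C)cc1O[Si](C(C)C)(C(C)C)C(C)C
F7 | step 11 | 3-[2,4-bis(TIPSO)phenyl]-3-hydroxy-1-{3-[(R)-2-(TBSO)-3-methylbut-3-enyl]-2-hydroxy-4,6-bis(TIPSO)phenyl}-2-(3-methylbut-2-enyl)propan-1-one (diastereomers at the two new centres) | C=C(C)[C@H](O[Si](C)(C)C(C)(C)C)Cc1c(O)c(C(=O)C(CC=C(C)C)C(O)c2ccc(O[Si](C(C)C)(C(C)C)C(C)C)cc2O[Si](C(C)C)(C(C)C)C(C)C)c(O[Si](C(C)C)(C(C)C)C(C)C)cc1O[Si](C(C)C)(C(C)C)C(C)C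
F8 | step 12 | 1-(2,2-dibromovinyl)-2,4-bis(triisopropylsilyloxy)benzene | BrC(Br)=Cc1ccc(O[Si](C(C)C)(C(C)C)C(C)C)cc1O[Si](C(C)C)(C(C)C)C(C)C
F9 | step 12 | 1-ethynyl-2,4-bis(triisopropylsilyloxy)benzene | C#Cc1ccc(O[Si](C(C)C)(C(C)C)C(C)C)cc1O[Si](C(C)C)(C(C)C)C(C)C
F10 | step 12 | 2-{1-hydroxy-3-[2,4-bis(TIPSO)phenyl]prop-2-ynyl}-6-[(R)-2-(TBSO)-3-methylbut-3-enyl]-3,5-bis(TIPSO)phenol (epimers at the carbinol) | C=C(C)[C@H](O[Si](C)(C)C(C)(C)C)Cc1c(O)c(C(O)C#Cc2ccc(O[Si](C(C)C)(C(C)C)C(C)C)cc2O[Si](C(C)C)(C(C)C)C(C)C)c(O[Si](C(C)C)(C(C)C)C(C)C)cc1O[Si](C(C)C)(C(C)C)C(C)C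
F11 | step 12 | 1-{3-[(R)-2-(TBSO)-3-methylbut-3-enyl]-2-hydroxy-4,6-bis(TIPSO)phenyl}-3-[2,4-bis(TIPSO)phenyl]prop-2-yn-1-one | C=C(C)[C@H](O[Si](C)(C)C(C)(C)C)Cc1c(O)c(C(=O)C#Cc2ccc(O[Si](C(C)C)(C(C)C)C(C)C)cc2O[Si](C(C)C)(C(C)C)C(C)C)c(O[Si](C(C)C)(C(C)C)C(C)C)cc1O[Si](C(C)C)(C(C)C)C(C)C
F12 | step 12 | 8-[(R)-2-(TBSO)-3-methylbut-3-enyl]-5,7-bis(TIPSO)-2-[2,4-bis(TIPSO)phenyl]chromen-4-one | C=C(C)[C@H](O[Si](C)(C)C(C)(C)C)Cc1c(O[Si](C(C)C)(C(C)C)C(C)C)cc(O[Si](C(C)C)(C(C)C)C(C)C)c2c(=O)cc(-c3ccc(O[Si](C(C)C)(C(C)C)C(C)C)cc3O[Si](C(C)C)(C(C)C)C(C)C)oc12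
A1 | alternative 1 | 8-[(E)-4-hydroxy-3-methylbut-2-enyl]-5,7-bis(methoxymethoxy)-2-[2,4-bis(methoxymethoxy)phenyl]-3-(3-methylbut-2-enyl)chromen-4-one | OC/C(C)=C/Cc1c(OCOC)cc(OCOC)c2c(=O)c(CC=C(C)C)c(-c3ccc(OCOC)cc3OCOC)oc12
A2 | alternative 1 | 8-{[(2R,3R)-3-(hydroxymethyl)-3-methyloxiran-2-yl]methyl}-5,7-bis(methoxymethoxy)-2-[2,4-bis(methoxymethoxy)phenyl]-3-(3-methylbut-2-enyl)chromen-4-one | OC[C@@]1(C)O[C@@H]1Cc1c(OCOC)cc(OCOC)c2c(=O)c(CC=C(C)C)c(-c3ccc(OCOC)cc3OCOC)oc12
A3 | alternative 1 | 5,7,2',4'-tetrakis(methoxymethyl) ether of 30 | C=C(C)[C@H](O)Cc1c(OCOC)cc(OCOC)c2c(=O)c(CC=C(C)C)c(-c3ccc(OCOC)cc3OCOC)oc12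
A4 | alternative 2 | 1-{2-bromo-3-[(R)-2-(tert-butyldimethylsilyloxy)-3-methylbut-3-enyl]-4,6-bis(methoxymethoxy)phenyl}-3-[2,4-bis(methoxymethoxy)phenyl]-2-(3-methylbut-2-enyl)propane-1,3-dione | C=C(C)[C@H](O[Si](C)(C)C(C)(C)C)Cc1c(OCOC)cc(OCOC)c(C(=O)C(CC=C(C)C)C(=O)c2ccc(OCOC)cc2OCOC)c1Br
A5 | alternative 2 | O2''-tert-butyldimethylsilyl 5,7,2',4'-tetrakis(methoxymethyl) ether of 30 | C=C(C)[C@H](O[Si](C)(C)C(C)(C)C)Cc1c(OCOC)cc(OCOC)c2c(=O)c(CC=C(C)C)c(-c3ccc(OCOC)cc3OCOC)oc12
A6 | alternative 3 | 2-[(R)-2-(tert-butyldimethylsilyloxy)-3-methylbut-3-enyl]-6-iodo-3,5-bis(methoxymethoxy)phenol | C=C(C)[C@H](O[Si](C)(C)C(C)(C)C)Cc1c(O)c(I)c(OCOC)cc1OCOC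
A7 | alternative 3 | 1-ethynyl-2,4-bis(methoxymethoxy)benzene | C#Cc1ccc(OCOC)cc1OCOC
A8 | alternative 3 | 8-[(R)-2-(tert-butyldimethylsilyloxy)-3-methylbut-3-enyl]-5,7-bis(methoxymethoxy)-2-[2,4-bis(methoxymethoxy)phenyl]chromen-4-one | C=C(C)[C@H](O[Si](C)(C)C(C)(C)C)Cc1c(OCOC)cc(OCOC)c2c(=O)cc(-c3ccc(OCOC)cc3OCOC)oc12
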